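**Retrosynthetic overview**
1. Atom labels: ring C1 (ketone), C2 (methyl-bearing oxirane carbon), C3 (oxirane CH), C4 (CH2), C5 (side-chain carbon), C6 (ester carbon); chain C7 (=CH2), C8 (C=O), C9=C10, C11 (C–OOH).
2. Last bond: C11–OOH by radical C–H hydroperoxidation of an isopropyl dienone; before that, the C1 ketone and C6 tiglate come from a cis-1,2-diol.
3. Oxirane: peracid epoxidation of C2=C3 on the face opposite a cis-fused acetonide, which is the face of the side chain.
4. Key disconnection C5–C7: intermolecular addition of an α-keto radical (from a bromomethyl enone) to the diene terminus of toluene cis-dihydrodiol acetonide, anti to the acetonide, with hydrogen-atom transfer to C4; C7=CH2 then by Mannich methylenation.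
5. Ring order: the carbocycle is the toluene ring itself (enzymatic cis-dihydroxylation sets C6), then the temporary dioxolane, then the oxirane; no carbocycle-forming step.

Assumption: recombinant E. coli JM109 (pDTG601) expressing toluene dioxygenase is available as a whole-cell catalyst, and (E)-5-methylhex-3-en-2-one is bought as the E isomer.

**Step 1**
Reactants: 1 toluene
Product: 2 (1S,2R)-3-methylcyclohexa-3,5-diene-1,2-diol
Conditions: E. coli JM109 (pDTG601) whole cells (toluene dioxygenase), glucose, air, pH 7.2 buffer, 30 °C; EtOAc extraction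
Reagents that add atoms: dioxygen, O=O
Why: Enzymatic arene cis-dihydroxylation (toluene dioxygenase biooxidation) delivers both oxygens to one face in >99% ee, which fixes the carbinol carbon that becomes C6 as S (kept to the end) and the future ketone carbon C1 as R.

**Step 2**
Reactants: 2 (1S,2R)-3-methylcyclohexa-3,5-diene-1,2-diol
Product: 3 (3aR,7aS)-2,2,4-trimethyl-3a,7a-dihydro-1,3-benzodioxole
Conditions: 2,2-dimethoxypropane, TsOH (cat.), acetone, 0 °C
Reagents that add atoms: 2,2-dimethoxypropane, COC(C)(C)OC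
Why: Acid-catalysed transketalisation of the cis-diol gives the cis-fused dioxolane, which prevents dehydration to cresol and shields one face of the diene without touching a stereocentre.

**Step 3**
Reactants: 4 (E)-5-methylhex-3-en-2-one
Product: 6 (E)-1-bromo-5-methylhex-3-en-2-one, via silyl dienol ether 5 (not isolated)
Conditions: LiN(iPr)2, THF, −78 °C; TMSCl; then NBS, THF, −78 to 0 °C
Reagents that add atoms: N-bromosuccinimide, O=C1CCC(=O)N1Br; chlorotrimethylsilane, C[Si](C)(C)Cl (silyl group of intermediate 5 only)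
Why: Kinetic deprotonation of the enone occurs at the methyl group, and electrophilic bromination of the resulting 2-silyloxydiene (silyl enol ether halogenation) gives the bromomethyl enone regioselectively with no stereocentre involved.

**Step 4**
Reactants: 3 (3aR,7aS)-2,2,4-trimethyl-3a,7a-dihydro-1,3-benzodioxole; 6 (E)-1-bromo-5-methylhex-3-en-2-one
Product: 7 (E)-5-methyl-1-[(3aR,7S,7aS)-2,2,4-trimethyl-3a,6,7,7a-tetrahydro-1,3-benzodioxol-7-yl]hex-3-en-2-one
Conditions: Ru(bpy)3Cl2 (1 mol %), Hantzsch ester (1.3 equiv), iPr2NEt (20 mol %), NaHCO3 (2 equiv), DMF, blue LEDs, 20 °C; 6 (1.5 equiv) added over 4 h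
Reagents that add atoms: none
Why: Proposed new method: the photoreduced (monovalent) ruthenium complex reduces 6 to the electrophilic α-keto radical, which adds to the unsubstituted diene terminus C5 (not the methyl-bearing C2) on the face opposite the cis-fused dioxolane, and the bulky Hantzsch ester then transfers hydrogen to the less hindered terminus C4 of the resulting allyl radical, so the C5–C7 bond and the C5 stereocentre (S, side chain trans to the C6 oxygen) are set in one radical step while the C2=C3 alkene is kept; the closest known reactions are the photoredox reductive (Giese-type) hydroalkylation of alkenes with α-bromo carbonyl compounds and the anti-selective additions to arene cis-diol acetonides.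

**Step 5**
Reactants: 7 (E)-5-methyl-1-[(3aR,7S,7aS)-2,2,4-trimethyl-3a,6,7,7a-tetrahydro-1,3-benzodioxol-7-yl]hex-3-en-2-one
Product: 10 (E)-6-methyl-2-[(3aR,7S,7aS)-2,2,4-trimethyl-3a,6,7,7a-tetrahydro-1,3-benzodioxol-7-yl]hepta-1,4-dien-3-one, via Mannich base 8 (not isolated), via methiodide 9 (not isolated)
Conditions: LiN(iPr)2, THF, −78 °C; Me2N=CH2 iodide (Eschenmoser's salt), −78 °C to rt; MeI, MeOH, rt; aq. NaHCO3, CH2Cl2
Reagents that add atoms: N,N-dimethylmethyleneiminium iodide, C=[N+](C)C.[I-]; iodomethane, CI (methyl of intermediate 9 only)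
Why: Kinetic enolisation at C7, the only sp3 α-carbon of the enone, followed by Mannich reaction and elimination of the quaternised amine (Eschenmoser methylenation) installs the exocyclic C7=CH2, destroying the transient C7 stereocentre and leaving C5 untouched.

**Step 6**
Reactants: 10 (E)-6-methyl-2-[(3aR,7S,7aS)-2,2,4-trimethyl-3a,6,7,7a-tetrahydro-1,3-benzodioxol-7-yl]hepta-1,4-dien-3-one
Product: 11 (E)-2-[(1S,2S,3S,4S,6S)-2,3-(isopropylidenedioxy)-1-methyl-7-oxabicyclo[4.1.0]heptan-4-yl]-6-methylhepta-1,4-dien-3-one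
Conditions: mCPBA, NaHCO3, CH2Cl2, 0 °C
Reagents that add atoms: 3-chloroperoxybenzoic acid, OOC(=O)c1cccc(Cl)c1
Why: Prilezhaev epoxidation occurs only at the electron-rich trisubstituted ring alkene (both side-chain alkenes are conjugated to the ketone) and from the face opposite the pseudo-axial allylic dioxolane oxygen, which is the face of the equatorial side chain, so C2 and C3 are set with the oxirane cis to the side chain.

**Step 7**
Reactants: 11 (E)-2-[(1S,2S,3S,4S,6S)-2,3-(isopropylidenedioxy)-1-methyl-7-oxabicyclo[4.1.0]heptan-4-yl]-6-methylhepta-1,4-dien-3-one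
Product: 12 (E)-2-[(1R,2S,3S,4S,6S)-2,3-dihydroxy-1-methyl-7-oxabicyclo[4.1.0]heptan-4-yl]-6-methylhepta-1,4-dien-3-one
Conditions: AcOH/H2O (4:1), 35 °C
Reagents that add atoms: none
Why: Mild acid hydrolysis of the cis-fused isopropylidene acetal frees the cis-diol while the oxirane, flanked by oxygen-bearing carbons, is slow to ionise, and no stereocentre changes (the C1 descriptor changes by priority only).

**Step 8**
Reactants: 12 (E)-2-[(1R,2S,3S,4S,6S)-2,3-dihydroxy-1-methyl-7-oxabicyclo[4.1.0]heptan-4-yl]-6-methylhepta-1,4-dien-3-one; 13 (E)-2-methylbut-2-enoyl chloride (tigloyl chloride)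
Product: 14 (1R,2S,3S,4S,6S)-2-hydroxy-1-methyl-4-[(E)-6-methyl-3-oxohepta-1,4-dien-2-yl]-7-oxabicyclo[4.1.0]heptan-3-yl (E)-2-methylbut-2-enoate
Conditions: Me2SnCl2 (5 mol %), K2CO3, THF, 0 °C to rt
Reagents that add atoms: none
Why: Tin-mediated regioselective monoacylation of a cis-1,2-diol (stannylene activation) esterifies the equatorial, less hindered C6 hydroxyl rather than the pseudo-axial C1 hydroxyl next to the quaternary oxirane carbon, with retention at C6.

**Step 9**
Reactants: 14 (1R,2S,3S,4S,6S)-2-hydroxy-1-methyl-4-[(E)-6-methyl-3-oxohepta-1,4-dien-2-yl]-7-oxabicyclo[4.1.0]heptan-3-yl (E)-2-methylbut-2-enoate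
Product: 15 (1S,3S,4S,6S)-1-methyl-4-[(E)-6-methyl-3-oxohepta-1,4-dien-2-yl]-2-oxo-7-oxabicyclo[4.1.0]heptan-3-yl (E)-2-methylbut-2-enoate
Conditions: Dess–Martin periodinane, pyridine, CH2Cl2, 0 °C to rt
Reagents that add atoms: none
Why: Dess–Martin oxidation turns the remaining C1 alcohol into the ketone under near-neutral conditions that leave the oxirane, the dienone and the α-acyloxy centre C6 (already in the thermodynamically preferred trans relation to C5) unchanged.

**Step 10**
Reactants: 15 (1S,3S,4S,6S)-1-methyl-4-[(E)-6-methyl-3-oxohepta-1,4-dien-2-yl]-2-oxo-7-oxabicyclo[4.1.0]heptan-3-yl (E)-2-methylbut-2-enoate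
Product: 16 (1S,3S,4S,6S)-4-[(E)-6-hydroperoxy-6-methyl-3-oxohepta-1,4-dien-2-yl]-1-methyl-2-oxo-7-oxabicyclo[4.1.0]heptan-3-yl (E)-2-methylbut-2-enoate (CNP0284595.1)
Conditions: N-hydroxyphthalimide (20 mol %), 2,2′-azobis(4-methoxy-2,4-dimethylvaleronitrile) (5 mol %), O2 (1 atm), MeCN, 35 °C, stopped near 60% conversion, 15 recycled
Reagents that add atoms: dioxygen, O=O
Why: Radical-chain aerobic C–H hydroperoxidation (phthalimide-N-oxyl hydrogen abstraction, then oxygen trapping) selects the tertiary allylic C11–H, the only weak C–H that is unhindered and not deactivated by a neighbouring acyloxy or carbonyl group (the C5–H lies in the nodal plane of its alkene and is flanked by the ester), and reversible oxygen addition to the delocalised radical funnels to the conjugated E γ-hydroperoxy enone without creating a stereocentre.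

**Compound list**
1 | toluene | Cc1ccccc1 | starting material
2 | (1S,2R)-3-methylcyclohexa-3,5-diene-1,2-diol | CC1=CC=C[C@H](O)[C@@H]1O | intermediate
3 | (3aR,7aS)-2,2,4-trimethyl-3a,7a-dihydro-1,3-benzodioxole | CC1=CC=C[C@@H]2OC(C)(C)O[C@H]12 | intermediate
4 | (E)-5-methylhex-3-en-2-one | CC(=O)/C=C/C(C)C | starting material
5 | (E)-trimethyl[(5-methylhexa-1,3-dien-2-yl)oxy]silane | C=C(O[Si](C)(C)C)/C=C/C(C)C | intermediate
6 | (E)-1-bromo-5-methylhex-3-en-2-one | BrCC(=O)/C=C/C(C)C | intermediate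
7 | (E)-5-methyl-1-[(3aR,7S,7aS)-2,2,4-trimethyl-3a,6,7,7a-tetrahydro-1,3-benzodioxol-7-yl]hex-3-en-2-one (side chain trans to the dioxolane oxygens) | CC(C)/C=C/C(=O)C[C@@H]1CC=C(C)[C@H]2OC(C)(C)O[C@@H]12 | intermediate
8 | (E)-1-(dimethylamino)-6-methyl-2-[(3aR,7S,7aS)-2,2,4-trimethyl-3a,6,7,7a-tetrahydro-1,3-benzodioxol-7-yl]hept-4-en-3-one (both epimers at the aminomethyl-bearing carbon) | CC(C)/C=C/C(=O)C(CN(C)C)[C@@H]1CC=C(C)[C@H]2OC(C)(C)O[C@@H]12 | intermediate
9 | N-methyl quaternary ammonium iodide of 8 | CC(C)/C=C/C(=O)C(C[N+](C)(C)C)[C@@H]1CC=C(C)[C@H]2OC(C)(C)O[C@@H]12.[I-] | intermediate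
10 | (E)-6-methyl-2-[(3aR,7S,7aS)-2,2,4-trimethyl-3a,6,7,7a-tetrahydro-1,3-benzodioxol-7-yl]hepta-1,4-dien-3-one | CC(C)/C=C/C(=O)C(=C)[C@@H]1CC=C(C)[C@H]2OC(C)(C)O[C@@H]12 | intermediate
11 | (E)-2-[(1S,2S,3S,4S,6S)-2,3-(isopropylidenedioxy)-1-methyl-7-oxabicyclo[4.1.0]heptan-4-yl]-6-methylhepta-1,4-dien-3-one (oxirane cis to the side chain, trans to the dioxolane) | CC(C)/C=C/C(=O)C(=C)[C@@H]1C[C@@H]2O[C@]2(C)[C@H]3OC(C)(C)O[C@@H]13 | intermediate
12 | (E)-2-[(1R,2S,3S,4S,6S)-2,3-dihydroxy-1-methyl-7-oxabicyclo[4.1.0]heptan-4-yl]-6-methylhepta-1,4-dien-3-one | CC(C)/C=C/C(=O)C(=C)[C@@H]1C[C@@H]2O[C@]2(C)[C@@H](O)[C@H]1O | intermediate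
13 | (E)-2-methylbut-2-enoyl chloride (tigloyl chloride) | C/C=C(\C)C(Cl)=O | starting material
14 | (1R,2S,3S,4S,6S)-2-hydroxy-1-methyl-4-[(E)-6-methyl-3-oxohepta-1,4-dien-2-yl]-7-oxabicyclo[4.1.0]heptan-3-yl (E)-2-methylbut-2-enoate | CC(C)/C=C/C(=O)C(=C)[C@@H]1C[C@@H]2O[C@]2(C)[C@@H](O)[C@H]1OC(=O)/C(C)=C/C | intermediate
15 | (1S,3S,4S,6S)-1-methyl-4-[(E)-6-methyl-3-oxohepta-1,4-dien-2-yl]-2-oxo-7-oxabicyclo[4.1.0]heptan-3-yl (E)-2-methylbut-2-enoate | CC(C)/C=C/C(=O)C(=C)[C@@H]1C[C@@H]2O[C@]2(C)C(=O)[C@H]1OC(=O)/C(C)=C/C | intermediate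
16 | (1S,3S,4S,6S)-4-[(E)-6-hydroperoxy-6-methyl-3-oxohepta-1,4-dien-2-yl]-1-methyl-2-oxo-7-oxabicyclo[4.1.0]heptan-3-yl (E)-2-methylbut-2-enoate | C=C(C(=O)/C=C/C(C)(C)OO)[C@@H]1C[C@@H]2O[C@]2(C)C(=O)[C@H]1OC(=O)/C(C)=C/C | target

**Totals**
Total step count: 10. Longest linear sequence: 9 (steps 1, 2, 4, 5, 6, 7, 8, 9, 10).

**Three steps most likely to fail**

Step 4. The risks are hydrogen delivery to the wrong allyl terminus (C2 instead of C4), simple reduction of 6, and diene dimerisation. The fallback sets out from 3 and 6 and comes back at 7. Cu(dap)2Cl (monovalent copper; dap = 2,9-bis(4-methoxyphenyl)-1,10-phenanthroline), green LEDs, MeCN gives an atom-transfer radical addition in which the allyl radical is closed by bromine transfer from the divalent copper bromide. This yields the allylic bromide adduct F1, formed together with its 1,4-regioisomer, which leads to the same allyl system. Pd(PPh3)4 (zerovalent palladium) with Bu3SnH in THF then places hydride at the less substituted allyl terminus and gives 7.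

Step 7. The risk is acid opening of the trisubstituted oxirane, or participation by the freed C1 hydroxyl, during acetonide hydrolysis. The fallback sets out from 10 and comes back at 12. The acetonide is hydrolysed before the oxirane exists (AcOH/H2O, 40 °C) to the ene-diol F2. Et3SiCl/imidazole in DMF gives the bis(triethylsilyl) ether F3. mCPBA again attacks anti to the pseudo-axial allylic silyloxy group and gives the epoxy bis(triethylsilyl) ether F4. AcOH/THF/H2O at 20 °C removes both silyl groups without opening the oxirane and gives 12.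

Step 10. The risk is competing abstraction of the C5 or C6 hydrogen and over-oxidation. The fallback sets out from 11 and comes back at 16. KN(SiMe3)2, THF, −78 °C, then an AcOH quench, effects γ-deprotonation (C7 no longer bears hydrogen) and kinetic α-protonation to give the prenyl ketone acetonide F5. The operations of steps 7, 8 and 9 then give the prenyl ketone diol F6, the prenyl ketone hydroxy tiglate F7 and the prenyl ketone keto ester F8. A Schenck ene reaction with singlet oxygen (tetraphenylporphyrin, O2, visible light, CH2Cl2, −20 °C) on the only electron-rich alkene, with abstraction of a C9 hydrogen, gives 16.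

**Further compounds**
F1 | step 4 | (E)-1-[(3aR,7S,7aS)-6-bromo-2,2,4-trimethyl-3a,6,7,7a-tetrahydro-1,3-benzodioxol-7-yl]-5-methylhex-3-en-2-one (allylic bromide adduct, both epimers at the bromine-bearing carbon) | CC(C)/C=C/C(=O)C[C@@H]1C(Br)C=C(C)[C@H]2OC(C)(C)O[C@@H]12
F2 | step 7 | (E)-2-[(1S,5R,6S)-5,6-dihydroxy-4-methylcyclohex-3-en-1-yl]-6-methylhepta-1,4-dien-3-one (ene-diol) | CC(C)/C=C/C(=O)C(=C)[C@@H]1CC=C(C)[C@@H](O)[C@H]1O
F3 | step 7 | bis(triethylsilyl) ether of F2 | CC(C)/C=C/C(=O)C(=C)[C@@H]1CC=C(C)[C@@H](O[Si](CC)(CC)CC)[C@H]1O[Si](CC)(CC)CC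
F4 | step 7 | bis(triethylsilyl) ether of 12 (epoxy bis(triethylsilyl) ether) | CC(C)/C=C/C(=O)C(=C)[C@@H]1C[C@@H]2O[C@]2(C)[C@@H](O[Si](CC)(CC)CC)[C@H]1O[Si](CC)(CC)CC
F5 | step 10 | 2-[(1S,2S,3S,4S,6S)-2,3-(isopropylidenedioxy)-1-methyl-7-oxabicyclo[4.1.0]heptan-4-yl]-6-methylhepta-1,5-dien-3-one (prenyl ketone acetonide) | C=C(C(=O)CC=C(C)C)[C@@H]1C[C@@H]2O[C@]2(C)[C@H]3OC(C)(C)O[C@@H]13
F6 | step 10 | 2-[(1R,2S,3S,4S,6S)-2,3-dihydroxy-1-methyl-7-oxabicyclo[4.1.0]heptan-4-yl]-6-methylhepta-1,5-dien-3-one (prenyl ketone diol) | C=C(C(=O)CC=C(C)C)[C@@H]1C[C@@H]2O[C@]2(C)[C@@H](O)[C@H]1O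
F7 | step 10 | (1R,2S,3S,4S,6S)-2-hydroxy-1-methyl-4-(6-methyl-3-oxohepta-1,5-dien-2-yl)-7-oxabicyclo[4.1.0]heptan-3-yl (E)-2-methylbut-2-enoate (prenyl ketone hydroxy tiglate) | C=C(C(=O)CC=C(C)C)[C@@H]1C[C@@H]2O[C@]2(C)[C@@H](O)[C@H]1OC(=O)/C(C)=C/C
F8 | step 10 | (1S,3S,4S,6S)-1-methyl-4-(6-methyl-3-oxohepta-1,5-dien-2-yl)-2-oxo-7-oxabicyclo[4.1.0]heptan-3-yl (E)-2-methylbut-2-enoate (prenyl ketone keto ester) | C=C(C(=O)CC=C(C)C)[C@@H]1C[C@@H]2O[C@]2(C)C(=O)[C@H]1OC(=O)/C(C)=C/C
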